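(All runs are simulated on assumed constants; scatter was added.)

**The product.** Bis adduct is what the next run is judged on, so decide whether the next flask can take 1.50 equiv of solid reagent instead of 2.1 equiv and still be stopped at 50 min.

| setting | north-east | south-east | flask |
|---|---|---|---|
| starting material | 0.10 M | 0.10 M | 0.10 M |
| solid reagent | 2.1 equiv | 3.3 equiv | 1.50 equiv |
| remark | run made earlier | run made earlier |  |
| time |  |  | 50 min |

- north-east (time / min: bis adduct / %, starting material / %): 8.00: 0, 95.2; 15.0: 0.4, 85.5; 25.0: 3.2, 72.1; 30.0: 3.3, 66.5; 40.0: 6.3, 54.5; 50.0: 10.0, 45.9
- south-east (time / min: bis adduct / %, starting material / %): 4.00: 0, 98.9; 6.00: 0.4, 96.3; 12.0: 0, 89.4; 20.0: 1.3, 79.7; 30.0: 3.0, 66.9; 50.0: 10.7, 46.1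

(standard deviation of a reading: 0.5 percentage points)

- amount of bis adduct at 50 min, in percent of the starting material charged
- concentration of partner in solution at 50 min, in percent of saturation

- solid reagent is a solid; its amount is given per volume of the solution
- at the start none of the solid reagent is in solution
- partner is what solid reagent becomes in solution

**The ratio.** Take bis adduct to arise from a second addition of partner onto a mono adduct, and divide its rate by the rate of loss of starting material: [partner] and time cancel, so bis adduct follows the starting material consumed and, early on, its square. The north-east and south-east runs consumed 54.0% on average by 50.0 min, and their readings of 10.0% and 10.7% give 0.355 for the bis number, bis adduct over the square of the fraction consumed, a working form of the selectivity factor.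

**The charge.** Those runs read 45.9% and 46.1% starting material at 2.1 equiv and 3.3 equiv, so extra solid shows no effect within the scatter. Reckon the partner used by these two additions by then, one per starting material consumed and one more per bis adduct, as 0.644 equiv, which is less than the 1.50 equiv charged; partner standing in solution comes on top of that. Charge the smaller amount and commit to 10.4% bis adduct. The readings show no [partner], so set no figure on saturation.

**The forecast.** It says 10.2% bis adduct and 90% of saturation: “Partner should sit slightly below saturation because reaction drains it while dissolution refills it.”

**The result.** The flask gives 10.5% bis adduct and 29.0% of saturation, and at 50.0 min partner is made 1.04 times as fast as it is used up. Put the 45.9% starting material left in this flask into the bis number and it returns 10.4%, a reckoning that holds no [partner].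

    starting material + partner → mono adduct (k = 0.0210 M⁻¹ s⁻¹)
    partner + mono adduct → bis adduct (k = 0.0120 M⁻¹ s⁻¹)
    partner + bis adduct → triple product (k = 0.00840 M⁻¹ s⁻¹)
    partner + triple product → tetra adduct (k = 0.0500 M⁻¹ s⁻¹)
    solid reagent ⇌ partner, rate k5*(cs5 - [partner]) while solid is left; crystals form when [partner] > cs5 (solubility = 0.0530 M, k = 6.80 × 10⁻⁴ s⁻¹)

**Second flask.** Read the same flask at 30 min: it holds 66.5% starting material, so the bis number gives 3.98%, and the computed bis adduct there is 3.64%.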